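**Plan**
1. Cuts, in retrosynthetic order: the two O-benzyl groups; the oxolane C2–H and carbinol O–H (replaced by a C2–O bond, giving an oxetane acetal, 2,7-dioxabicyclo[3.2.0]heptane); H2 across C4–C5 (enol ether); then a retro-[2+2] through C3–C(carbinol) and C2–O(carbinol), giving O-benzylisovanillin and a 3-benzylfuran with a Me3Si blocking group; last the benzylic C–C bond of the furan.
2. Enabling feature: the oxolane is a reduced furan, and its O1–C2 unit lies 1,3 to the carbinol oxygen across the C3–C(carbinol) bond, so carbinol C, carbinol O, C2 and C3 can form one oxetane fused to a furan C=C edge.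
3. Forward: Negishi coupling gives the silylated 3-benzylfuran; a Paternò–Büchi photocycloaddition with the aldehyde joins the two halves and forms the oxetane; Si is removed; the enol ether is hydrogenated; i-Bu2AlH opens the oxetane acetal to the oxolane carbinol; resolution; debenzylation.
4. Stereochemistry: exo-selective cycloaddition sets C3 against the carbinol carbon; hydrogenation from the convex face of the bicycle gives the 3,4-cis ring; the cycloaddition is racemic, so the absolute configuration comes from an acylative kinetic resolution with (R)-benzotetramisole.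

Key step: step 4

Remark: 9–12 are racemates, written as the enantiomer that leads to 14. Furan 7 is numbered O1, C2 (Si), C3 (benzyl), C4, C5; its C4 and C5 become C3 and C2 of the oxolane of 14, whose numbering (O1, C2–C5) is used in the Why lines from step 5 on.

**Step 1**
Reactants: 1 3-bromofuran
Product: 3 (3-bromofuran-2-yl)trimethylsilane, via 3-bromo-2-lithiofuran 2 (not isolated)
Conditions: LiN(i-Pr)2 (1.05 equiv), THF, −78 °C; then Me3SiCl, −78 °C → rt
Reagents that add atoms: chlorotrimethylsilane C[Si](C)(C)Cl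
Why: Directed lithiation, in which LiN(i-Pr)2 removes the most acidic proton of 1 (C2, between the ring oxygen and bromine) at a temperature where bromine does not migrate, and the lithiofuran is silylated.

**Step 2**
Reactants: 4 [3-(benzyloxy)-4-methoxyphenyl]methanol
Product: 5 2-(benzyloxy)-4-(chloromethyl)-1-methoxybenzene
Conditions: SOCl2 (1.2 equiv), CH2Cl2, 0 °C → rt
Reagents that add atoms: thionyl chloride O=S(Cl)Cl
Why: Chlorination of a benzylic alcohol through its chlorosulfite, made easy by the electron-rich arene.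

**Step 3**
Reactants: 5 2-(benzyloxy)-4-(chloromethyl)-1-methoxybenzene; 3 (3-bromofuran-2-yl)trimethylsilane
Product: 7 {3-[3-(benzyloxy)-4-methoxybenzyl]furan-2-yl}trimethylsilane, via [3-(benzyloxy)-4-methoxybenzyl]zinc chloride 6 (not isolated)
Conditions: Zn dust, LiCl, THF, rt; then 3, Pd(OAc)2 (2 mol %), SPhos (4 mol %), THF, rt → 50 °C
Reagents that add atoms: none
Why: Negishi coupling, in which zinc inserts into the benzylic C–Cl bond and zerovalent palladium (from Pd(OAc)2 and SPhos) couples the benzylic zinc chloride with the hetaryl bromide, while the C–Si bond and the benzyl ether are inert.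

**Step 4**
Reactants: 7 {3-[3-(benzyloxy)-4-methoxybenzyl]furan-2-yl}trimethylsilane; 8 3-(benzyloxy)-4-methoxybenzaldehyde
Product: 9 rac-{(1R,5R,6S)-4-[3-(benzyloxy)-4-methoxybenzyl]-6-[3-(benzyloxy)-4-methoxyphenyl]-2,7-dioxabicyclo[3.2.0]hept-3-en-3-yl}trimethylsilane (6-aryl exo)
Conditions: hν (λ > 320 nm, Pyrex-filtered medium-pressure Hg lamp), degassed benzene, 10 °C, 7 in excess (3 equiv, recovered)
Reagents that add atoms: none
Why: Paternò–Büchi [2+2] photocycloaddition, in which the n,π* triplet of 8 bonds through oxygen to the unsubstituted α-carbon C5 of furan 7, and after intersystem crossing the 1,4-biradical (a benzylic radical and an allyl radical ending on the oxygen- and silicon-bearing C2) collapses between the carbinol carbon and furan C4, the bond that joins the two halves. The closest known reaction type is the furan–aldehyde photocycloaddition used as a photochemical aldol equivalent, including its 2-silylfuran variant that reacts only at the double bond remote from silicon. One ring is closed, the oxetane, by radical–radical combination in a four-membered (formal [2+2]) mode, cis-fused to the dihydrofuran. Of the three new stereocentres the two ring-fusion carbons are cis by the geometry of the four-membered ring, and the aryl-bearing carbon is set by the exo preference of the biradical closure (aryl turned away from the five-membered ring), which is the relation between C3 and the carbinol carbon of 14; there is no absolute control, so 9 should be racemic. The step needs site selectivity for the C4=C5 bond of the furan, secured by the Me3Si group at C2 (steric shielding of that α-carbon and stabilisation of the allyl radical terminus), and exo selectivity, secured by the compact fused transition structure. The excess of 7 should intercept the triplet before it abstracts benzylic hydrogen.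

**Step 5**
Reactants: 9 rac-{(1R,5R,6S)-4-[3-(benzyloxy)-4-methoxybenzyl]-6-[3-(benzyloxy)-4-methoxyphenyl]-2,7-dioxabicyclo[3.2.0]hept-3-en-3-yl}trimethylsilane
Product: 10 rac-(1S,5R,6S)-4-[3-(benzyloxy)-4-methoxybenzyl]-6-[3-(benzyloxy)-4-methoxyphenyl]-2,7-dioxabicyclo[3.2.0]hept-3-ene
Conditions: Bu4NF (1.5 equiv), THF–H2O (20:1), 0 → 40 °C
Reagents that add atoms: none
Why: Fluoride-induced protodesilylation of an α-oxygenated alkenylsilane, in which fluoride attacks silicon and the sp2 carbanion next to oxygen is protonated by water, while the base-stable oxetane acetal and the benzyl ethers are untouched.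

**Step 6**
Reactants: 10 rac-(1S,5R,6S)-4-[3-(benzyloxy)-4-methoxybenzyl]-6-[3-(benzyloxy)-4-methoxyphenyl]-2,7-dioxabicyclo[3.2.0]hept-3-ene
Product: 11 rac-(1S,4R,5R,6S)-4-[3-(benzyloxy)-4-methoxybenzyl]-6-[3-(benzyloxy)-4-methoxyphenyl]-2,7-dioxabicyclo[3.2.0]heptane
Conditions: H2 (1 atm), 5% Rh/Al2O3, EtOAc, K2CO3 (trace), rt
Reagents that add atoms: none
Why: Heterogeneous syn hydrogenation of the enol ether from the convex face of the cis-fused bicycle (away from the oxetane), which puts the new C4–H trans to the oxetane and the benzyl group cis to the C3–carbinol bond; rhodium is chosen because it should reduce enol ethers without hydrogenolysis of the benzyl ethers or of the benzylic oxetane C–O bond.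

**Step 7**
Reactants: 11 rac-(1S,4R,5R,6S)-4-[3-(benzyloxy)-4-methoxybenzyl]-6-[3-(benzyloxy)-4-methoxyphenyl]-2,7-dioxabicyclo[3.2.0]heptane
Product: 12 rac-(S)-{(3S,4R)-4-[3-(benzyloxy)-4-methoxybenzyl]oxolan-3-yl}[3-(benzyloxy)-4-methoxyphenyl]methanol
Conditions: i-Bu2AlH (3 equiv), CH2Cl2, −78 → −20 °C; aq. potassium sodium tartrate
Reagents that add atoms: none
Why: Reductive cleavage of a bicyclic acetal by a Lewis-acidic aluminium hydride, in which i-Bu2AlH coordinates the oxetane oxygen, the strained acetal C–O bond ionises to the five-membered oxocarbenium ion and hydride adds to C2, giving the oxolane CH2 and the free carbinol without touching a stereocentre.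

**Step 8**
Reactants: 12 rac-(S)-{(3S,4R)-4-[3-(benzyloxy)-4-methoxybenzyl]oxolan-3-yl}[3-(benzyloxy)-4-methoxyphenyl]methanol
Product: 13 (S)-{(3S,4R)-4-[3-(benzyloxy)-4-methoxybenzyl]oxolan-3-yl}[3-(benzyloxy)-4-methoxyphenyl]methanol
Conditions: (R)-benzotetramisole (4 mol %), (i-PrCO)2O (0.6 equiv), i-Pr2NEt (0.6 equiv), Na2SO4, CHCl3, 0 °C, run to about 55% conversion; chromatography
Reagents that add atoms: none
Why: Acylative kinetic resolution of an aryl alkyl carbinol by a chiral isothiourea acyl-transfer catalyst, whose N-acyl isothiouronium ion stacks with the aryl ring and is expected to acylate the (R)-carbinol enantiomer faster, so that the (S)-carbinol 13 remains and is separated from the ester.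

**Step 9**
Reactants: 13 (S)-{(3S,4R)-4-[3-(benzyloxy)-4-methoxybenzyl]oxolan-3-yl}[3-(benzyloxy)-4-methoxyphenyl]methanol
Product: 14 (S)-[(3S,4R)-4-(3-hydroxy-4-methoxybenzyl)oxolan-3-yl](3-hydroxy-4-methoxyphenyl)methanol
Conditions: H2 (1 atm), 10% Pd/C, EtOAc–EtOH, Et3N (trace), rt, stopped after uptake of 2 equiv
Reagents that add atoms: none
Why: Hydrogenolysis of the two aryl benzyl ethers under neutral conditions, which should be much faster than cleavage of the secondary benzylic C–OH bond, so the three stereocentres are untouched.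

**Compound list**
1 | 3-bromofuran | Brc1ccoc1 | starting material
2 | 3-bromo-2-lithiofuran | [Li]c1occc1Br | intermediate (not isolated)
3 | (3-bromofuran-2-yl)trimethylsilane | C[Si](C)(C)c1occc1Br | intermediate
4 | [3-(benzyloxy)-4-methoxyphenyl]methanol | COc1ccc(CO)cc1OCc1ccccc1 | starting material
5 | 2-(benzyloxy)-4-(chloromethyl)-1-methoxybenzene | COc1ccc(CCl)cc1OCc1ccccc1 | intermediate
6 | [3-(benzyloxy)-4-methoxybenzyl]zinc chloride | COc1ccc(C[Zn]Cl)cc1OCc1ccccc1 | intermediate (not isolated)
7 | {3-[3-(benzyloxy)-4-methoxybenzyl]furan-2-yl}trimethylsilane | COc1ccc(Cc2ccoc2[Si](C)(C)C)cc1OCc1ccccc1 | intermediate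
8 | 3-(benzyloxy)-4-methoxybenzaldehyde | COc1ccc(C=O)cc1OCc1ccccc1 | starting material
9 | rac-{(1R,5R,6S)-4-[3-(benzyloxy)-4-methoxybenzyl]-6-[3-(benzyloxy)-4-methoxyphenyl]-2,7-dioxabicyclo[3.2.0]hept-3-en-3-yl}trimethylsilane | COc1ccc(CC2=C([Si](C)(C)C)O[C@@H]3[C@H]2[C@H](O3)c2ccc(OC)c(OCc4ccccc4)c2)cc1OCc1ccccc1 | intermediate (racemate)
10 | rac-(1S,5R,6S)-4-[3-(benzyloxy)-4-methoxybenzyl]-6-[3-(benzyloxy)-4-methoxyphenyl]-2,7-dioxabicyclo[3.2.0]hept-3-ene | COc1ccc(CC2=CO[C@@H]3[C@H]2[C@H](O3)c2ccc(OC)c(OCc4ccccc4)c2)cc1OCc1ccccc1 | intermediate (racemate)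
11 | rac-(1S,4R,5R,6S)-4-[3-(benzyloxy)-4-methoxybenzyl]-6-[3-(benzyloxy)-4-methoxyphenyl]-2,7-dioxabicyclo[3.2.0]heptane | COc1ccc(C[C@H]2CO[C@@H]3[C@H]2[C@H](O3)c2ccc(OC)c(OCc4ccccc4)c2)cc1OCc1ccccc1 | intermediate (racemate)
12 | rac-(S)-{(3S,4R)-4-[3-(benzyloxy)-4-methoxybenzyl]oxolan-3-yl}[3-(benzyloxy)-4-methoxyphenyl]methanol | COc1ccc(C[C@H]2COC[C@H]2[C@H](O)c2ccc(OC)c(OCc3ccccc3)c2)cc1OCc1ccccc1 | intermediate (racemate)
13 | (S)-{(3S,4R)-4-[3-(benzyloxy)-4-methoxybenzyl]oxolan-3-yl}[3-(benzyloxy)-4-methoxyphenyl]methanol | COc1ccc(C[C@H]2COC[C@H]2[C@H](O)c2ccc(OC)c(OCc3ccccc3)c2)cc1OCc1ccccc1 | intermediate (single enantiomer)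
14 | (S)-[(3S,4R)-4-(3-hydroxy-4-methoxybenzyl)oxolan-3-yl](3-hydroxy-4-methoxyphenyl)methanol | COc1ccc(C[C@H]2COC[C@H]2[C@H](O)c2ccc(OC)c(O)c2)cc1O | target

**Totals and risks**
Total step count: 9. Longest linear sequence: 8 steps (steps 2–9 from 4, or steps 1 and 3–9 from 1).

Steps most likely to fail:

- **Step 4.** The cycloaddition may stall or go astray. The alkoxy-substituted aldehyde has a low-lying π,π* triplet that adds slowly, so hydrogen abstraction from the doubly activated benzylic CH2 of 7, or addition across the silylated double bond, may compete. The fallback sets out from 8 and comes back at 10, so step 5 is not needed either. Aldehyde 8 is irradiated under the same conditions in benzene with commercial furan in large excess, which should give the parent exo photoadduct rac-(1S,5R,6S)-6-[3-(benzyloxy)-4-methoxyphenyl]-2,7-dioxabicyclo[3.2.0]hept-3-ene F1. Bromine adds to its enol ether (CH2Cl2, −78 °C) to give the trans-dibromide rac-(1R,3R,4S,5R,6S)-3,4-dibromo-6-[3-(benzyloxy)-4-methoxyphenyl]-2,7-dioxabicyclo[3.2.0]heptane F2, which is not isolated and loses HBr on addition of DBU to give the bromo enol ether rac-(1R,5R,6S)-4-bromo-6-[3-(benzyloxy)-4-methoxyphenyl]-2,7-dioxabicyclo[3.2.0]hept-3-ene F3. Negishi coupling of F3 with the benzylic zinc chloride 6 (Pd(OAc)2, SPhos, THF) then gives 10. The benzyl group is attached after the cycloaddition, where no regiochemical question arises.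

- **Step 7.** Chemoselectivity of the acetal cleavage may be lost: the benzylic C–O bond of the oxetane may ionise (p-alkoxybenzyl cation) instead of the acetal C–O bond, which would deoxygenate the carbinol carbon. The fallback sets out from 11 and comes back at 12. Dilute aqueous acid (0.05 M HCl, THF–H2O, 0 °C) hydrolyses the oxetane acetal to the lactol rac-(3R,4R)-4-[3-(benzyloxy)-4-methoxybenzyl]-3-{(S)-[3-(benzyloxy)-4-methoxyphenyl](hydroxy)methyl}oxolan-2-ol F4 (anomer mixture). NaBH4 (MeOH, 0 °C) reduces it to the triol rac-(2S,3R)-3-[3-(benzyloxy)-4-methoxybenzyl]-2-{(S)-[3-(benzyloxy)-4-methoxyphenyl](hydroxy)methyl}butane-1,4-diol F5. A Mitsunobu cyclodehydration (PPh3, DIAD, THF), which activates a primary hydroxyl in preference to the hindered secondary one, closes the oxolane between the two primary hydroxyls to give 12.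

- **Step 8.** Enantiodiscrimination in the acyl transfer may be insufficient, because the carbinol is flanked by two bulky groups, or the faster-reacting enantiomer may be the wanted one. The fallback sets out from 12 and comes back at 13. Racemic 12 is esterified with (S)-2-methoxy-2-phenylacetic acid (DCC, DMAP, CH2Cl2). The two diastereomeric esters, (S)-{(3S,4R)-4-[3-(benzyloxy)-4-methoxybenzyl]oxolan-3-yl}[3-(benzyloxy)-4-methoxyphenyl]methyl (S)-2-methoxy-2-phenylacetate F6 and (R)-{(3R,4S)-4-[3-(benzyloxy)-4-methoxybenzyl]oxolan-3-yl}[3-(benzyloxy)-4-methoxyphenyl]methyl (S)-2-methoxy-2-phenylacetate F7, are separated by chromatography or crystallisation. F6 is saponified (LiOH, THF–H2O) to 13.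

**Further compounds**
F1 | step 4 | rac-(1S,5R,6S)-6-[3-(benzyloxy)-4-methoxyphenyl]-2,7-dioxabicyclo[3.2.0]hept-3-ene | C1=CO[C@@H]2[C@H]1[C@H](O2)c1ccc(OC)c(OCc2ccccc2)c1
F2 | step 4 | rac-(1R,3R,4S,5R,6S)-3,4-dibromo-6-[3-(benzyloxy)-4-methoxyphenyl]-2,7-dioxabicyclo[3.2.0]heptane | Br[C@@H]1[C@@H](Br)O[C@@H]2[C@H]1[C@H](O2)c1ccc(OC)c(OCc2ccccc2)c1
F3 | step 4 | rac-(1R,5R,6S)-4-bromo-6-[3-(benzyloxy)-4-methoxyphenyl]-2,7-dioxabicyclo[3.2.0]hept-3-ene | BrC1=CO[C@@H]2[C@H]1[C@H](O2)c1ccc(OC)c(OCc2ccccc2)c1
F4 | step 7 | rac-(3R,4R)-4-[3-(benzyloxy)-4-methoxybenzyl]-3-{(S)-[3-(benzyloxy)-4-methoxyphenyl](hydroxy)methyl}oxolan-2-ol | COc1ccc(C[C@H]2COC(O)[C@H]2[C@H](O)c2ccc(OC)c(OCc3ccccc3)c2)cc1OCc1ccccc1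
F5 | step 7 | rac-(2S,3R)-3-[3-(benzyloxy)-4-methoxybenzyl]-2-{(S)-[3-(benzyloxy)-4-methoxyphenyl](hydroxy)methyl}butane-1,4-diol | COc1ccc(C[C@@H](CO)[C@@H](CO)[C@H](O)c2ccc(OC)c(OCc3ccccc3)c2)cc1OCc1ccccc1
F6 | step 8 | (S)-{(3S,4R)-4-[3-(benzyloxy)-4-methoxybenzyl]oxolan-3-yl}[3-(benzyloxy)-4-methoxyphenyl]methyl (S)-2-methoxy-2-phenylacetate | COc1ccc(C[C@H]2COC[C@H]2[C@H](OC(=O)[C@@H](OC)c2ccccc2)c2ccc(OC)c(OCc3ccccc3)c2)cc1OCc1ccccc1
F7 | step 8 | (R)-{(3R,4S)-4-[3-(benzyloxy)-4-methoxybenzyl]oxolan-3-yl}[3-(benzyloxy)-4-methoxyphenyl]methyl (S)-2-methoxy-2-phenylacetate | COc1ccc(C[C@@H]2COC[C@@H]2[C@@H](OC(=O)[C@@H](OC)c2ccccc2)c2ccc(OC)c(OCc3ccccc3)c2)cc1OCc1ccccc1
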